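Assumption: the SMILES has no stereocentre and no stereodescriptor, and marchantin-type 18-membered cyclophanes are conformationally mobile at room temperature. The target is therefore treated as achiral, and no step sets or risks stereochemistry.

## Retrosynthetic overview
1. The macrocycle is opened at its most hindered bond, C-ring O to quinone C-2. The 18-membered ring closes last, at the quinone oxidation level, by phenoxide addition–elimination on a 2-bromo-1,4-benzoquinone with no protecting groups.
2. The bromoquinone bis-phenol comes from an all-methyl-ether seco compound by global BBr3 demethylation and selective hydroquinone oxidation.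
3. The D–CH2CH2–A bibenzyl comes from an A-ring styrene and 2-bromo-3-iodo-1,4-dimethoxybenzene by hydroboration and C–I-selective B-alkyl Suzuki coupling. There is no Wittig/hydrogenation sequence, so the C–Br bond survives.
4. The B–CH2CH2–C bibenzyl comes from 3-vinylanisole and a B-ring bromide by a second B-alkyl Suzuki coupling. The A–O–B ether comes from an SNAr on 4-fluorobenzaldehyde.
5. All four six-membered rings are purchased. The only ring formed is the macrocycle, in the final step.

## Route

**Step 1**
Reactants: 1, 5-bromo-2-methoxyphenol; 2, 4-fluorobenzaldehyde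
Product: 3, 4-(5-bromo-2-methoxyphenoxy)benzaldehyde
Conditions: K2CO3, DMSO, 110 °C
Reagents that add atoms: none beyond reactants 1 and 2
Why: This is an SNAr in which the para-formyl group activates C–F toward the phenoxide while the unactivated C–Br is inert, the same reaction type as the classical isovanillin/4-fluorobenzaldehyde ether synthesis.

**Step 2**
Reactants: 3; 4, 3-vinylanisole (1-ethenyl-3-methoxybenzene)
Product: 5, 4-{2-methoxy-5-[2-(3-methoxyphenyl)ethyl]phenoxy}benzaldehyde
Conditions: 4, 9-BBN, THF, 0 °C to rt; aq K3PO4; then 3, PdCl2(dppf) (5 mol %), DMF, 60 °C; non-oxidative work-up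
Reagents that add atoms: none beyond reactants 3 and 4 (9-BBN delivers only H)
Why: Anti-Markovnikov hydroboration followed by B-alkyl Suzuki–Miyaura coupling at the only C–Br gives the saturated bibenzyl directly, and residual B–H is destroyed by aqueous base before 3 is added, so the aldehyde survives.

**Step 3**
Reactants: 5
Product: 6, 1-(4-ethenylphenoxy)-2-methoxy-5-[2-(3-methoxyphenyl)ethyl]benzene
Conditions: MePPh3Br, KOtBu, THF, 0 °C to rt
Reagents that add atoms: methyltriphenylphosphonium bromide, C[P+](c1ccccc1)(c1ccccc1)c1ccccc1.[Br-]
Why: This is a Wittig methylenation of a non-enolisable aryl aldehyde with a non-stabilised ylide, and the molecule contains no other electrophile.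

**Step 4**
Reactants: 7, 2-bromo-1,4-dimethoxybenzene
Product: 8, 2-bromo-3-iodo-1,4-dimethoxybenzene
Conditions: LDA, THF, −78 °C; I2, −78 °C to rt
Reagents that add atoms: iodine, II
Why: This is a directed ortho-metalation in which LDA removes the most acidic proton, H-3 flanked by Br and OMe, without Br/Li exchange, and the aryllithium does not collapse to the aryne at −78 °C before the iodine quench.

**Step 5**
Reactants: 6; 8
Product: 9, 2-bromo-1,4-dimethoxy-3-[2-(4-{2-methoxy-5-[2-(3-methoxyphenyl)ethyl]phenoxy}phenyl)ethyl]benzene
Conditions: 6, 9-BBN, THF, 0 °C to rt; then 8 (1.2 equiv), PdCl2(dppf), AsPh3, Cs2CO3, DMF–H2O, 50 °C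
Reagents that add atoms: none beyond reactants 6 and 8 (9-BBN delivers only H)
Why: In this hydroboration/B-alkyl Suzuki–Miyaura sequence, oxidative addition at C–I is much faster than at the flanked, electron-rich C–Br, so the bromide is kept as the later leaving group and no C–Br-threatening hydrogenation is needed.

**Step 6**
Reactants: 9
Product: 10, 2-bromo-3-[2-(4-{2-hydroxy-5-[2-(3-hydroxyphenyl)ethyl]phenoxy}phenyl)ethyl]benzene-1,4-diol
Conditions: BBr3 (8 equiv), CH2Cl2, −78 °C to rt; degassed H2O
Reagents that add atoms: none
Why: BBr3-mediated aryl methyl ether cleavage removes all four O-methyl groups, while the diaryl ether (two sp2 C–O bonds) and the aryl bromide are inert.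

**Step 7**
Reactants: 10
Product: 11, 2-bromo-3-[2-(4-{2-hydroxy-5-[2-(3-hydroxyphenyl)ethyl]phenoxy}phenyl)ethyl]cyclohexa-2,5-diene-1,4-dione
Conditions: Ag2O (1.5 equiv), MgSO4, Et2O–THF, rt, 15 min, dark; filter through Celite
Reagents that add atoms: none
Why: In this hydroquinone-to-quinone oxidation the low-potential hydroquinone reacts with Ag2O within minutes, and the two monophenols, which are far harder to oxidise, are spared by the limited oxidant and short contact time.

**Step 8 (key step)**
Reactants: 11
Product: 12, marchantinquinone
Conditions: Cs2CO3 (2.5 equiv), 4 Å MS, MeCN (0.5 mM), 0 °C to rt, Ar, dark, 1–3 h; AcOH quench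
Reagents that add atoms: none
Why: Proposed new method: this is a macrocyclic, protecting-group-free version of the well-known intermolecular phenoxide/2-halo-1,4-quinone addition–elimination (vinylogous acyl substitution, related to SNAr diaryl-ether macrocyclisations). The C-ring phenoxide adds to C-2 and the adduct loses bromide irreversibly, whereas oxa-Michael addition at C-5/C-6 is reversible because aryloxide is a good leaving group. The B-ring phenoxide cannot compete intramolecularly, since it would have to form a strained 12-membered [8]paracyclophane, and it is hindered by its ortho-aryloxy group. High dilution suppresses intermolecular attack, and the short base exposure limits alkylquinone tautomerisation.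

## Compound list
1 | 5-bromo-2-methoxyphenol | COc1ccc(Br)cc1O | starting material
2 | 4-fluorobenzaldehyde | O=Cc1ccc(F)cc1 | starting material
3 | 4-(5-bromo-2-methoxyphenoxy)benzaldehyde | COc1ccc(Br)cc1Oc1ccc(C=O)cc1 | intermediate
4 | 3-vinylanisole | C=Cc1cccc(OC)c1 | starting material
5 | 4-{2-methoxy-5-[2-(3-methoxyphenyl)ethyl]phenoxy}benzaldehyde | COc1ccc(CCc2cccc(OC)c2)cc1Oc1ccc(C=O)cc1 | intermediate
6 | 1-(4-ethenylphenoxy)-2-methoxy-5-[2-(3-methoxyphenyl)ethyl]benzene | COc1ccc(CCc2cccc(OC)c2)cc1Oc1ccc(C=C)cc1 | intermediate
7 | 2-bromo-1,4-dimethoxybenzene | COc1ccc(OC)c(Br)c1 | starting material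
8 | 2-bromo-3-iodo-1,4-dimethoxybenzene | COc1ccc(OC)c(I)c1Br | intermediate
9 | tetramethyl ether seco-bromide | COc1ccc(CCc2cccc(OC)c2)cc1Oc1ccc(CCc2c(OC)ccc(OC)c2Br)cc1 | intermediate
10 | seco bromohydroquinone bis-phenol | Oc1ccc(CCc2cccc(O)c2)cc1Oc1ccc(CCc2c(O)ccc(O)c2Br)cc1 | intermediate
11 | seco 2-bromo-1,4-benzoquinone bis-phenol | Oc1ccc(CCc2cccc(O)c2)cc1Oc1ccc(CCC2=C(Br)C(=O)C=CC2=O)cc1 | intermediate
12 | marchantinquinone (achiral, C28H22O5) | O=C1C=CC(=O)C2=C1CCc1ccc(cc1)Oc1cc(ccc1O)CCc1cccc(c1)O2 | target

## Summary
Total step count: 8
Longest linear sequence: 7 (steps 1, 2, 3, 5, 6, 7, 8). Step 4 is the one-step side branch.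

Three steps most likely to fail:

1. **Step 8.** The risks are Michael addition at C-5/C-6 instead of ipso attack at C-2, oligomerisation, interference from the free B-ring phenoxide, and base-sensitivity of the alkylquinone.
   - Fallback: change the ring-closing bond.
   - Make the quinone aryl ether intermolecularly from the free C-ring-phenol analogue of 6 and excess 2,3-dibromo-1,4-benzoquinone.
   - Reduce and O-methylate to the 2-aryloxy-3-bromo-1,4-dimethoxyarene.
   - Close the macrocycle at the D–CH2 bond by 9-BBN hydroboration and high-dilution intramolecular B-alkyl Suzuki coupling, then finish with BBr3/Ag2O.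
2. **Step 5.** The iodide is di-ortho-substituted and must couple without touching the neighbouring C–Br.
   - Fallback: switch to olefination.
   - Convert 7 with LDA/DMF into 2-bromo-3,6-dimethoxybenzaldehyde.
   - Convert aldehyde 5 into its benzylic phosphonium salt with NaBH4, PBr3 and PPh3.
   - Carry out the Wittig coupling, then reduce the stilbene with diimide (TsNHNH2, NaOAc), which spares C–Br.
3. **Step 7.** The risks are over-oxidation of the 4-alkyl-2-aryloxyphenol B ring and instability of an unprotected phenol/bromoquinone on concentration.
   - Fallback: use an orthogonally protected series, with the B-ring OH as a benzyl ether (from 2-benzyloxy-5-bromophenol) and the C-ring OH as a TIPS ether (from 3-vinylphenol).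
   - Generate the bromoquinone by CAN oxidative demethylation of ring D.
   - Trigger ring closure by CsF desilylation.
   - Finish with H2/Pd–C debenzylation and Ag2O reoxidation of the hydroquinone.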